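## Analysis of the target

The target is a plakortin-type polyketide endoperoxide acid. Its core is a 1,2-dioxane (O1, O2, C3, C4, C5, C6; O2 on C3, O1 on C6) carrying the acetic acid arm (C1–C2) on C3, an ethyl group on C4, and on C6 both an ethyl group and the (1E,4R,5E)-4-ethyl-2-methylocta-1,5-dienyl chain (C7–C14). Read from the SMILES, the configuration is 3R,4R,6R,10R. The CH2CO2H group, the C4 ethyl group and the alkenyl chain lie on one face of the ring and the C6 ethyl group on the other. In the chair with C4-ethyl equatorial, the alkenyl chain is equatorial while CH2CO2H and the C6 ethyl group are axial.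

C10 is insulated from the ring by the trisubstituted C7=C8 alkene and must be set on its own. The sensitive sites are:
- the O–O bond (reducing metals, phosphines, hydrides, hydrogenation);
- the tertiary, allylic C6–O1 bond, which ionises with acid;
- the β-peroxy acid C1–C2–C3–O2, which can open by retro-oxa-Michael reaction with base;
- the two alkenes, which rule out late ozonolysis or hydrogenation.

The hardest feature is C6, the fully substituted peroxy-bearing ring carbon. Its two carbon substituents, ethyl and the 2-methylalkenyl group, are of almost equal steric demand, so neither a ring closure at C6 nor an equilibration can tell them apart. The second difficulty is the 3,4-cis relation with an axial acetic acid arm, which is the less stable arrangement. The move this structure invites is to replace size discrimination at C6 by a stereoelectronic one: distinguish an oxygen from a carbon substituent through the anomeric effect, then exchange the oxygen for carbon along the axial direction.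

## Retrosynthetic reasoning

**20 to 19.** Only the acid is masked as its methyl ester. The ester hydrolysis is left to the last step so that the β-peroxy carboxylate is never exposed to further reagents.

**19 to 18 (cut C2–C3).** The C3–O2 bond is not cut, because closing it by conjugate addition would place the two-carbon arm equatorial (3,4-trans). Instead the C2–C3 bond is formed by adding an acetate enolate equivalent to the ring cation generated at C3 of the cyclic peroxyacetal 18. The nucleophile enters axially, which is cis to the equatorial C4 ethyl group, and C1–C2 arrive at the correct oxidation level.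

**18 to 17 (cut C6–CH2 of the ethyl group; key step).** In 17, C6 carries a methoxy group and the alkenyl chain. An oxygen and a carbon substituent are told apart by the anomeric effect: methoxy axial, alkenyl equatorial. Exchanging the axial methoxy group for ethyl, with the ethyl group entering axially, gives exactly the C6 configuration of the target. Two other cuts at C6 were considered and fail. Cutting C6–C7 (alkenyl as the entering group) would place the alkenyl chain axial, which is the C6 epimer. Cutting C6–O1 (peroxide capturing an allyl cation) offers no element that distinguishes the two faces. The forward reaction must transfer an ethyl group to a ring peroxycarbenium carbon without reducing the O–O bond.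

**17 to 14 (cut C3–O2 and C6–O1).** Both ring C–O bonds are formed in one operation by letting the simplest peroxide (the reagent of step 9) bridge the masked aldehyde carbon C3 and the ketone carbon C6 of the acyclic enone acetal 14. The precursor has only the C4 and C10 stereocentres. C3 and C6 of 17 are anomeric, thermodynamically controlled, and both are later replaced.

**14 to 7 and 11 (cut C6–C7).** Acylation of the alkenyl metal derived from iodide 7 by Weinreb amide 11 joins two halves of similar size. The E geometry of C7=C8 is already fixed in 7, and the enone is exactly what step 9 needs.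

**11 to 10 to 9 to 8.** The C4 stereocentre comes from conjugate addition of an ethyl group to the commercial menthyloxy butenolide 8, anti to the auxiliary. The ring of 9 already holds C3 at the aldehyde level and C6 at the acid level, so no redox adjustment is needed.

**7 to 5 to 4 to 2 to 1.** The E-alkenyl iodide comes from methyl-alumination of alkyne 5, and 5 from aldehyde 4 by one-carbon homologation. Aldehyde 4 arises by cutting C9–C10 in a Claisen rearrangement of the vinyl ether of allylic alcohol 2. This transfers the easily set carbinol stereocentre to C10 and fixes the E C11=C12 alkene. Alcohol 2 comes from enal 1 by catalytic asymmetric ethyl addition.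

## Alternatives that were turned down

**Alternative 1:** the textbook route, cutting C3–O2.
- Forward key step: base-mediated 6-exo oxa-Michael addition of the tertiary allylic hydroperoxide A1 onto its own (E)-enoate. A1 would be made by acid-mediated perhydrolysis of the corresponding tertiary allylic alcohol, or by radical hydroperoxidation (Co(acac)2, O2, Et3SiH).
- Why turned down: C6 of A1 is created by capture of a planar allyl cation or radical flanked by ethyl and alkenyl, so it forms as both epimers. In the chair-like cyclisation the enoate carbon takes the equatorial site, giving mainly 3,4-trans, which is also the thermodynamic isomer, so reversibility cannot correct it. Ester 19 would be a minor member of four isomers, at a step count no lower than the chosen route.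

**Alternative 2:** cutting both ring C–O bonds in a cycloaddition on a carbocyclic template.
- Forward key step: [4+2] addition of singlet oxygen to (5R)-1,5-diethylcyclohexa-1,3-diene A2, anti to the C5 ethyl group. The bicyclic endoperoxide A3 would fix C3, C4 and C6 at once and distinguish the future C7 from the C6 ethyl group by topology. Ozonolysis of the etheno bridge would give the cis-dialdehyde A4.
- Why turned down: stereochemically this is the most attractive option, but the end game spends what the key step wins. The neopentyl C7 aldehyde of A4 would have to become the E trisubstituted alkene by olefination with a non-stabilised secondary carbanion, which has poor geometric control. The C3 formyl group is one carbon short and sits on a peroxy carbon bearing H, so it is prone to Kornblum–DeLaMare cleavage with base. Differentiating and homologating the two aldehydes adds at least six steps, and enantioenriched A2 is not trivial to make.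

**Alternative 3:** cutting C6–C7, a convergent union at the quaternary carbon.
- Forward key step: Lewis-acid ionisation of the 6-ethyl-6-methoxy peroxyketal A5 and addition of the side chain as an alkenyl nucleophile (alane 6 or a derived trifluoroborate) to the C6 peroxycarbenium ion.
- Why turned down: the entering group takes the axial position, trans to the pseudo-equatorial C4 ethyl group. The product would be the C6 epimer A6, with alkenyl axial and ethyl equatorial. The cis-1,3 relation of alkenyl and C4-ethyl could only arise through a 1,3-diaxial or twist-boat transition state. The target needs ethyl, not alkenyl, to be the entering group, which is the chosen route.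

Key step: step 10

## Route

Remarks on the chemistry:
- Atom numbers C1–C14, O1 and O2 are those of the target throughout.
- Compounds 16 and 17 are drawn as their expected major anomers (hydroxy or methoxy axial at C3 and C6). Minor anomers are expected alongside and are equally usable, because step 10 and step 11 pass through planar cations.

Step 1
Reactants: 1 (E)-pent-2-enal
Product: 2 (3R,4E)-hept-4-en-3-ol
Conditions: Et2Zn (1.5 equiv), (2R)-3-exo-(dimethylamino)isoborneol (5 mol%), toluene, 0 °C; then H2O
Reagents that add atoms: diethylzinc, CC[Zn]CC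
Why: Amino-alcohol-catalysed 1,2-addition of a dialkylzinc to an enal; the (2R) ligand, antipode of the one that gives (S)-carbinols, should set the carbinol centre as R.

Step 2
Reactants: 2 (3R,4E)-hept-4-en-3-ol
Product: 4 (3R,4E)-3-ethylhept-4-enal, via allyl vinyl ether 3 (not isolated)
Conditions: ethyl vinyl ether (solvent), Hg(OAc)2 (10 mol%), reflux; concentrate; toluene, 120 °C, sealed tube
Reagents that add atoms: ethyl vinyl ether, C=COCC
Why: Transvinylation followed by Claisen rearrangement through a chair with the carbinol ethyl group equatorial; the C–O stereocentre is traded suprafacially for the C10 carbon stereocentre (R) and the new C11=C12 alkene is E.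

Step 3
Reactants: 4 (3R,4E)-3-ethylhept-4-enal
Product: 5 (4R,5E)-4-ethyloct-5-en-1-yne
Conditions: dimethyl (1-diazo-2-oxopropyl)phosphonate, K2CO3, MeOH, 0 °C to rt
Reagents that add atoms: dimethyl (1-diazo-2-oxopropyl)phosphonate, CC(=O)C(=[N+]=[N-])P(=O)(OC)OC
Why: Seyferth–Gilbert homologation with the Ohira–Bestmann reagent under mild base; the stereocentre is β to the aldehyde and cannot epimerise.

Step 4
Reactants: 5 (4R,5E)-4-ethyloct-5-en-1-yne
Product: 7 (1E,4R,5E)-4-ethyl-1-iodo-2-methylocta-1,5-diene, via alkenylalane 6 (not isolated)
Conditions: Me3Al (2 equiv), Cp2ZrCl2 (0.2 equiv), CH2Cl2, 0 °C to rt; then I2, THF, −30 °C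
Reagents that add atoms: trimethylaluminium, C[Al](C)C; iodine, II
Why: Negishi zirconium-catalysed syn-carboalumination places methyl on the internal and aluminium on the terminal alkyne carbon; iodinolysis with retention fixes the E geometry of the future C7=C8 alkene.

Step 5
Reactants: 8 (5R)-5-{[(1R,2S,5R)-5-methyl-2-(propan-2-yl)cyclohexyl]oxy}furan-2(5H)-one
Product: 9 (4R,5R)-4-ethyl-5-{[(1R,2S,5R)-5-methyl-2-(propan-2-yl)cyclohexyl]oxy}oxolan-2-one
Conditions: EtMgBr, CuBr·SMe2 (10 mol%), THF, −78 °C; then H2O
Reagents that add atoms: ethylmagnesium bromide, CC[Mg]Br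
Why: Copper-catalysed conjugate addition to the butenolide anti to the menthyloxy group on the acetal carbon sets C4 (R); C3 and C6 are already at the aldehyde and acid oxidation levels.

Step 6
Reactants: 9 (4R,5R)-4-ethyl-5-{[(1R,2S,5R)-5-methyl-2-(propan-2-yl)cyclohexyl]oxy}oxolan-2-one
Product: 10 methyl (3R)-3-ethyl-4,4-dimethoxybutanoate
Conditions: MeOH, p-toluenesulfonic acid (5 mol%), 3 Å molecular sieves, rt
Reagents that add atoms: methanol, CO
Why: Acid-catalysed methanolysis of the pseudo-ester (acetal exchange and ring-opening transesterification) should give the open-chain ester acetal and free menthol; C4 is not touched.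

Step 7
Reactants: 10 methyl (3R)-3-ethyl-4,4-dimethoxybutanoate
Product: 11 (3R)-3-ethyl-N,4,4-trimethoxy-N-methylbutanamide
Conditions: MeNH(OMe)·HCl, i-PrMgCl, THF, −20 °C; then H2O
Reagents that add atoms: N,O-dimethylhydroxylamine hydrochloride, CNOC.Cl
Why: Weinreb amide formation from an ester with the magnesium amide of N,O-dimethylhydroxylamine; the acetal and C4 are inert.

Step 8
Reactants: 7 (1E,4R,5E)-4-ethyl-1-iodo-2-methylocta-1,5-diene, 11 (3R)-3-ethyl-N,4,4-trimethoxy-N-methylbutanamide
Product: 14 (2R,5E,8R,9E)-2,8-diethyl-1,1-dimethoxy-6-methyldodeca-5,9-dien-4-one, via alkenyllithium 12 (not isolated), via lithium hemiaminal alkoxide 13 (not isolated)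
Conditions: 7, t-BuLi (2 equiv), Et2O, −78 °C; then 11, −78 to 0 °C; then H2O
Reagents that add atoms: none
Why: Iodine–lithium exchange with retention of alkene geometry, then acylation by the Weinreb amide, whose chelated tetrahedral adduct prevents a second addition; this joins the two halves at C6–C7.

Step 9
Reactants: 14 (2R,5E,8R,9E)-2,8-diethyl-1,1-dimethoxy-6-methyldodeca-5,9-dien-4-one
Product: 17 (3S,4R,6R)-4-ethyl-6-[(1E,4R,5E)-4-ethyl-2-methylocta-1,5-dien-1-yl]-3,6-dimethoxy-1,2-dioxane, via hydroperoxy acetal 15 (not isolated), via hemiperketal 16 (not isolated)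
Conditions: anhydrous H2O2 in Et2O (3 equiv), camphor-10-sulfonic acid (10 mol%), CH2Cl2, 0 °C; then MeOH, pyridinium p-toluenesulfonate, 3 Å molecular sieves, rt
Reagents that add atoms: hydrogen peroxide, OO; methanol, CO
Why: Acid-catalysed perhydrolysis of the dimethyl acetal gives the α-methoxy hydroperoxide, which adds to the C6 ketone in a six-membered hemiperketal closure as known for δ-hydroperoxy enones, and acid methanolysis gives the methyl perketal; C3 and C6 are anomeric centres under thermodynamic control (methoxy axial, alkenyl equatorial) and are not final.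

Step 10
Reactants: 17 (3S,4R,6R)-4-ethyl-6-[(1E,4R,5E)-4-ethyl-2-methylocta-1,5-dien-1-yl]-3,6-dimethoxy-1,2-dioxane
Product: 18 (3S,4R,6R)-4,6-diethyl-6-[(1E,4R,5E)-4-ethyl-2-methylocta-1,5-dien-1-yl]-3-methoxy-1,2-dioxane
Conditions: Et3Al (3 equiv), CH2Cl2, −78 to −40 °C; then aq potassium sodium tartrate
Reagents that add atoms: triethylaluminium, CC[Al](CC)CC
Why: Proposed new method: Et3Al should bind the axial methoxy group at C6 of 17 and ionise the C6–OMe bond to the alkenyl-conjugated peroxycarbenium ion (O1=C6) paired with a methoxyaluminate, from which an ethyl group passes to C6. The closest known reaction types are the Lewis-acid-mediated substitution of 3-alkoxy-1,2-dioxanes by allylsilanes and silyl enol ethers through peroxycarbenium ions, and the C-alkylation of acetals and of anomeric fluorides of peroxide-containing trioxane lactols by trialkylaluminium reagents that leaves the O–O bond intact. No ring is closed; the step makes the C6–CH2CH3 bond and with it the fully substituted carbon. C6 is the only new stereocentre and is set by stereoelectronics, not by size: in the half-chair cation the C4 ethyl group is pseudo-equatorial, and ethyl enters along the axial direction through a chair-like transition state, on the face the axial methoxy group has just left, which puts it trans to the C4 ethyl group and leaves the alkenyl chain equatorial; entry from the other face would need a twist-boat or a 1,3-diaxial ethyl–ethyl contact. The step is stereoconvergent, because either C6 anomer of 17 gives the same cation. It needs three selectivities: C6 before C3 (a tertiary, alkenyl-stabilised ketal ionises far faster than a secondary acetal), transfer to C6 and not to C8 (the aluminate sits at C6 and C8 is fully substituted), and ethyl transfer ahead of β-hydride transfer or O–O reduction (low temperature, non-coordinating solvent, hindered peroxide).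

Step 11
Reactants: 18 (3S,4R,6R)-4,6-diethyl-6-[(1E,4R,5E)-4-ethyl-2-methylocta-1,5-dien-1-yl]-3-methoxy-1,2-dioxane
Product: 19 methyl 2-[(3R,4R,6R)-4,6-diethyl-6-[(1E,4R,5E)-4-ethyl-2-methylocta-1,5-dien-1-yl]-1,2-dioxan-3-yl]acetate
Conditions: CH2=C(OMe)OSi(t-Bu)Me2 (3 equiv), Me3SiOSO2CF3 (0.2 equiv), CH2Cl2, −78 °C
Reagents that add atoms: tert-butyl[(1-methoxyethenyl)oxy]dimethylsilane, C=C(OC)O[Si](C)(C)C(C)(C)C
Why: Lewis-acid-mediated substitution of a 3-alkoxy-1,2-dioxane by a silyl ketene acetal through the C3 peroxycarbenium ion (Mukaiyama type); axial attack on the half-chair that keeps the C4 ethyl group and the C6 alkenyl chain equatorial should set C3 cis to the C4 ethyl group (CH2CO2Me axial).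

Step 12
Reactants: 19 methyl 2-[(3R,4R,6R)-4,6-diethyl-6-[(1E,4R,5E)-4-ethyl-2-methylocta-1,5-dien-1-yl]-1,2-dioxan-3-yl]acetate
Product: 20 2-[(3R,4R,6R)-4,6-diethyl-6-[(1E,4R,5E)-4-ethyl-2-methylocta-1,5-dien-1-yl]-1,2-dioxan-3-yl]acetic acid
Conditions: LiOH (3 equiv), THF/H2O (3:1), 0 °C; then 1 M HCl to pH 3, 0 °C
Reagents that add atoms: lithium hydroxide, [Li+].[OH-]
Why: Saponification at 0 °C and brief cold acidification; short exposure to base should limit retro-oxa-Michael opening of the β-peroxy ester, and no stereocentre is touched.

## Compound list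

1 | (E)-pent-2-enal | CC/C=C/C=O | starting material
2 | (3R,4E)-hept-4-en-3-ol | CC[C@@H](O)/C=C/CC | intermediate
3 | (3R,4E)-3-(ethenyloxy)hept-4-ene (allyl vinyl ether, not isolated) | CC[C@@H](OC=C)/C=C/CC | intermediate
4 | (3R,4E)-3-ethylhept-4-enal | CC/C=C/[C@H](CC)CC=O | intermediate
5 | (4R,5E)-4-ethyloct-5-en-1-yne | CC/C=C/[C@H](CC)CC#C | intermediate
6 | [(1E,4R,5E)-4-ethyl-2-methylocta-1,5-dien-1-yl]dimethylaluminium (not isolated) | CC/C=C/[C@H](CC)C/C(C)=C/[Al](C)C | intermediate
7 | (1E,4R,5E)-4-ethyl-1-iodo-2-methylocta-1,5-diene | CC/C=C/[C@H](CC)C/C(C)=C/I | intermediate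
8 | (5R)-5-{[(1R,2S,5R)-5-methyl-2-(propan-2-yl)cyclohexyl]oxy}furan-2(5H)-one | C[C@@H]1CC[C@H]([C@@H](C1)O[C@@H]2OC(=O)C=C2)C(C)C | starting material
9 | (4R,5R)-4-ethyl-5-{[(1R,2S,5R)-5-methyl-2-(propan-2-yl)cyclohexyl]oxy}oxolan-2-one | C[C@@H]1CC[C@H]([C@@H](C1)O[C@@H]2OC(=O)C[C@H]2CC)C(C)C | intermediate
10 | methyl (3R)-3-ethyl-4,4-dimethoxybutanoate | COC(=O)C[C@@H](CC)C(OC)OC | intermediate
11 | (3R)-3-ethyl-N,4,4-trimethoxy-N-methylbutanamide | CON(C)C(=O)C[C@@H](CC)C(OC)OC | intermediate
12 | [(1E,4R,5E)-4-ethyl-2-methylocta-1,5-dien-1-yl]lithium (not isolated) | CC/C=C/[C@H](CC)C/C(C)=C/[Li] | intermediate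
13 | lithium alkoxide of the tetrahedral adduct of 12 and 11 (N-methoxy-N-methyl hemiaminal of 14; carbinol carbon not controlled, lost on collapse; not isolated) | CC/C=C/[C@H](CC)C/C(C)=C/C([O-])(C[C@@H](CC)C(OC)OC)N(C)OC.[Li+] | intermediate
14 | (2R,5E,8R,9E)-2,8-diethyl-1,1-dimethoxy-6-methyldodeca-5,9-dien-4-one | CC/C=C/[C@H](CC)C/C(C)=C/C(=O)C[C@@H](CC)C(OC)OC | intermediate
15 | (2R,5E,8R,9E)-2,8-diethyl-1-hydroperoxy-1-methoxy-6-methyldodeca-5,9-dien-4-one (both C1 epimers; not isolated) | CC/C=C/[C@H](CC)C/C(C)=C/C(=O)C[C@@H](CC)C(OC)OO | intermediate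
16 | (3R,5R,6S)-5-ethyl-3-[(1E,4R,5E)-4-ethyl-2-methylocta-1,5-dien-1-yl]-6-methoxy-1,2-dioxan-3-ol (major anomer; not isolated) | CC/C=C/[C@H](CC)C/C(C)=C/[C@@]1(O)C[C@@H](CC)[C@@H](OC)OO1 | intermediate
17 | (3S,4R,6R)-4-ethyl-6-[(1E,4R,5E)-4-ethyl-2-methylocta-1,5-dien-1-yl]-3,6-dimethoxy-1,2-dioxane (major anomer) | CC/C=C/[C@H](CC)C/C(C)=C/[C@@]1(OC)C[C@@H](CC)[C@@H](OC)OO1 | intermediate
18 | (3S,4R,6R)-4,6-diethyl-6-[(1E,4R,5E)-4-ethyl-2-methylocta-1,5-dien-1-yl]-3-methoxy-1,2-dioxane | CC/C=C/[C@H](CC)C/C(C)=C/[C@@]1(CC)C[C@@H](CC)[C@@H](OC)OO1 | intermediate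
19 | methyl 2-[(3R,4R,6R)-4,6-diethyl-6-[(1E,4R,5E)-4-ethyl-2-methylocta-1,5-dien-1-yl]-1,2-dioxan-3-yl]acetate | CC/C=C/[C@H](CC)C/C(C)=C/[C@@]1(CC)C[C@@H](CC)[C@@H](CC(=O)OC)OO1 | intermediate
20 | 2-[(3R,4R,6R)-4,6-diethyl-6-[(1E,4R,5E)-4-ethyl-2-methylocta-1,5-dien-1-yl]-1,2-dioxan-3-yl]acetic acid | CC/C=C/[C@H](CC)C/C(C)=C/[C@@]1(CC)C[C@@H](CC)[C@@H](CC(=O)O)OO1 | target

## Step count and least certain steps

Total step count: 12. Longest linear sequence: 9 steps (steps 1, 2, 3, 4, 8, 9, 10, 11, 12); the other branch (steps 5, 6, 7) joins at step 8.

**Step 10 (key step, proposed new method).**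
- Most likely to go wrong: β-hydride transfer from the ethylaluminium reagent to the peroxycarbenium ion instead of ethyl transfer. Other failure modes are ethyl delivery to C8 of the conjugated cation, loss of a proton from the cation to give a dienyl peroxide, and reduction of the O–O bond by the alane. All stem from the cation being both hindered and allylic.
- Fallback (known chemistry): set out from 14. 1,2-Addition of EtMgBr (CeCl3, THF, −78 °C) should give the tertiary allylic alcohol F1 as both C6 epimers. Treatment of F1 with anhydrous H2O2 and Re2O7 (5 mol%) in CH2Cl2 should exchange one acetal methoxy group for a hydroperoxy group and ionise the tertiary allylic alcohol; capture of the allyl cation by the hydroperoxide closes the ring. This gives 18 together with its C6 epimer F2, because nothing distinguishes the two faces. The two are separated, and F2 can be returned to the ionising conditions. The route is rejoined at 18.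

**Step 9.**
- Most likely to go wrong: incomplete ring closure, because the conjugated, β,β-disubstituted enone carbonyl is a poor acceptor for the hydroperoxide. Competing processes are acid-catalysed cyclodehydration of the 1,4-dicarbonyl system to a furan and conjugate addition of hydroperoxide at C8.
- Fallback: set out from 14. Mild aqueous acid hydrolysis of the acetal (oxalic acid on wet silica) should give the keto aldehyde F3. Used at once with ethereal H2O2 in MeCN, F3 should condense to the bridged peroxide F4 (a 2,3,7-trioxabicyclo[2.2.1]heptane, the known fate of 1,4-dicarbonyl compounds with H2O2). Acid methanolysis (MeOH, camphor-10-sulfonic acid) should then open the ether bridge at the tertiary allylic carbon and give 17, where the route is rejoined.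

**Step 11.**
- Most likely to go wrong: competing ionisation of the tertiary allylic C6–O1 bond by the Lewis acid, leading to ring opening, loss of the C6 configuration or capture of the allyl cation by the ketene acetal. Sluggish ionisation of the secondary peroxyacetal would make this worse.
- Fallback: set out from 18. Mild hydrolysis (aqueous AcOH, THF) should give the hemiacetal F5, which is in equilibrium with its open hydroperoxy aldehyde. Horner–Wadsworth–Emmons reaction with trimethyl phosphonoacetate (LiCl, i-Pr2NEt, MeCN) should give the hydroperoxy enoate F6, now with C6 defined. Amine-catalysed 6-exo oxa-Michael closure returns 19 together with its C3 epimer F7, which is expected to predominate and can be recycled by base-mediated retro-Michael reaction and re-closure. The route is rejoined at 19.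

**Step 12.**
- Most likely to go wrong: base-induced retro-oxa-Michael opening of the β-peroxy ester (deprotonation at C2 and expulsion of O2) during saponification.
- Fallback: set out from 18 and repeat the C3 substitution with 1,1-bis(trimethylsilyloxy)ethene in place of the methyl ketene acetal (Me3SiOSO2CF3, CH2Cl2, −78 °C). This should give the trimethylsilyl ester F8, which is cleaved on neutral aqueous work-up and delivers 20 directly without any basic step.

## Further compounds

F1 | step 10 | (3R,6E,9R,10E)-3,9-diethyl-5-ethyl-1,1-dimethoxy-7-methyltrideca-6,10-dien-5-ol skeleton: tertiary allylic alcohol from EtMgBr and 14, both C6 (target numbering) epimers | CC/C=C/[C@H](CC)C/C(C)=C/C(O)(CC)C[C@@H](CC)C(OC)OC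
F2 | step 10 | C6 epimer of 18, (3S,4R,6S)-4,6-diethyl-6-[(1E,4R,5E)-4-ethyl-2-methylocta-1,5-dien-1-yl]-3-methoxy-1,2-dioxane | CC/C=C/[C@H](CC)C/C(C)=C/[C@]1(CC)C[C@@H](CC)[C@@H](OC)OO1
F3 | step 9 | (2R,5E,8R,9E)-2,8-diethyl-6-methyl-4-oxododeca-5,9-dienal | CC/C=C/[C@H](CC)C/C(C)=C/C(=O)C[C@@H](CC)C=O
F4 | step 9 | bridged peroxide, 5-ethyl-1-[(1E,4R,5E)-4-ethyl-2-methylocta-1,5-dien-1-yl]-2,3,7-trioxabicyclo[2.2.1]heptane (ether bridge syn to the ring ethyl group) | CC/C=C/[C@H](CC)C/C(C)=C/[C@]12C[C@@H](CC)[C@@H](O2)OO1
F5 | step 11 | (4R,6R)-4,6-diethyl-6-[(1E,4R,5E)-4-ethyl-2-methylocta-1,5-dien-1-yl]-1,2-dioxan-3-ol (both anomers) | CC/C=C/[C@H](CC)C/C(C)=C/[C@@]1(CC)C[C@@H](CC)C(O)OO1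
F6 | step 11 | methyl (2E,4R,6R,7E,10R,11E)-4,6,10-triethyl-6-hydroperoxy-8-methyltetradeca-2,7,11-trienoate | CC/C=C/[C@H](CC)C/C(C)=C/[C@@](OO)(CC)C[C@@H](CC)/C=C/C(=O)OC
F7 | step 11 | C3 epimer of 19, methyl 2-[(3S,4R,6R)-4,6-diethyl-6-[(1E,4R,5E)-4-ethyl-2-methylocta-1,5-dien-1-yl]-1,2-dioxan-3-yl]acetate | CC/C=C/[C@H](CC)C/C(C)=C/[C@@]1(CC)C[C@@H](CC)[C@H](CC(=O)OC)OO1
F8 | step 12 | trimethylsilyl 2-[(3R,4R,6R)-4,6-diethyl-6-[(1E,4R,5E)-4-ethyl-2-methylocta-1,5-dien-1-yl]-1,2-dioxan-3-yl]acetate | CC/C=C/[C@H](CC)C/C(C)=C/[C@@]1(CC)C[C@@H](CC)[C@@H](CC(=O)O[Si](C)(C)C)OO1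
A1 | alternative 1 | methyl (2E,4R,7E,10R,11E)-4,6,10-triethyl-6-hydroperoxy-8-methyltetradeca-2,7,11-trienoate, both C6 epimers | CC/C=C/[C@H](CC)C/C(C)=C/C(CC)(OO)C[C@@H](CC)/C=C/C(=O)OC
A2 | alternative 2 | (5R)-1,5-diethylcyclohexa-1,3-diene | CCC1=CC=C[C@H](CC)C1
A3 | alternative 2 | 1,7-diethyl-2,3-dioxabicyclo[2.2.2]oct-5-ene, ethyl on C7 syn to the etheno bridge | C1=C[C@@]2(CC)C[C@@H](CC)[C@@H]1OO2
A4 | alternative 2 | cis-dialdehyde, 4,6-diethyl-1,2-dioxane-3,6-dicarbaldehyde with both formyl groups and the C4 ethyl group on one face | O=C[C@@]1(CC)C[C@@H](CC)[C@@H](C=O)OO1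
A5 | alternative 3 | methyl 2-[4,6-diethyl-6-methoxy-1,2-dioxan-3-yl]acetate, methoxy axial, ring stereocentres C3 and C4 as in the target | CC[C@@]1(OC)C[C@@H](CC)[C@@H](CC(=O)OC)OO1
A6 | alternative 3 | C6 epimer of 19, methyl 2-[(3R,4R,6S)-4,6-diethyl-6-[(1E,4R,5E)-4-ethyl-2-methylocta-1,5-dien-1-yl]-1,2-dioxan-3-yl]acetate | CC/C=C/[C@H](CC)C/C(C)=C/[C@]1(CC)C[C@@H](CC)[C@@H](CC(=O)OC)OO1
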